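**Retrosynthetic overview**

1. Locants and faces used below: ring carbons C1 (tertiary carbinol), C5 (ester-bearing), C6 (lactone oxygen), C7, C8, C9 (secondary OH), C10 (CH–CH3); C2–C4/C15 butenoyl chain; C11–C13 lactone carbons (C13 exocyclic CH2); C14 methyl; α is the ring face carrying the C6 oxygen and the C7 side chain, β the other.
2. Late disconnections: methylene by E1cB elimination of a C13 mesylate; γ-lactone from the C6 hydroxyl and a Weinreb amide; butenoyl chain from a C1 vinyl group (ozonolysis, allylboration, oxidation/isomerisation); C5 ester by acylation; C9 oxygen by Mitsunobu inversion.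
3. Key disconnection: the cycloheptane is cut at C9–C10 and C1–C5 into a 1,5-dialdehyde (C5 and C9, from ozonolysis of a cis-2-silyloxycyclopent-3-enyl unit) and a chiral 2-silyloxy allylic 1,2-bis(boronate) (C3–C2–C1–C10–C14), joined by a tandem double allylboration.
4. Enabling feature: in the seven-membered ring the carbinol carbons C9 and C5 flank the two-carbon unit C10–C1, and C1 carries an oxygen and an unsaturated carbon substituent, so C9(O)–C10–C1–C2=C3 and C5(O)–C1–C2=C3 are two homoallylic-alcohol retrons sharing one vinyl group.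
5. Ring order: bought cyclopentene → temporary γ-lactone (step 1, opened in step 4) → cyclopentene cleaved (step 6) → cycloheptane (key step) → γ-lactone (step 15) → exocyclic methylene (last).

Key step: step 9

Assumption: (S)-2-(cyclopent-2-en-1-yl)acetic acid is taken as a purchasable single enantiomer (otherwise it is reached by salt resolution of the commercial racemic acid).

**Route**

Step 1
Reactants: 1 (S)-2-(cyclopent-2-en-1-yl)acetic acid
Product: 2 (3aS,6R,6aR)-6-iodohexahydro-2H-cyclopenta[b]furan-2-one (cis-fused, iodine trans to the lactone oxygen)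
Conditions: I2, KI, NaHCO3, H2O/THF, 0 °C to rt, dark
Reagents that add atoms: iodine, II
Why: Iodolactonisation: anti opening of the iodonium ion by the tethered carboxylate (5-exo) forces the new C6–O bond cis to the C7 side chain and puts iodine trans to it, so C6 is set by the C7 centre.

Step 2
Reactants: 2 iodolactone
Product: 3 (3aS,6aR)-3,3a,4,6a-tetrahydro-2H-cyclopenta[b]furan-2-one
Conditions: DBU, THF, reflux
Reagents that add atoms: none
Why: E2 dehydroiodination: only a C9 hydrogen is anti-periplanar to iodine (H6 is syn), so the double bond should end between C5 and C9, next to the carbinol carbon, and no stereocentre changes.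

Step 3
Reactants: 3 bicyclic alkene lactone
Product: 5 (3R,3aS,6aS)-3-(hydroxymethyl)-3,3a,4,6a-tetrahydro-2H-cyclopenta[b]furan-2-one, via lithium enolate 4 (not isolated)
Conditions: LiN(i-Pr)2 (LDA), THF, −78 °C; then CH2O gas (from cracked paraformaldehyde), −78 to −20 °C; NH4Cl (aq)
Reagents that add atoms: formaldehyde, C=O
Why: Enolate hydroxymethylation (aldol addition to monomeric formaldehyde): the electrophile should enter on the convex face of the cis-fused bicycle, giving the 11R centre, which is removed again in step 16.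

Step 4
Reactants: 5 hydroxymethyl lactone
Product: 6 (2R)-3-hydroxy-2-[(1S,2S)-2-hydroxycyclopent-3-en-1-yl]-N-methoxy-N-methylpropanamide
Conditions: MeNHOMe·HCl, AlMe3, CH2Cl2, 0 °C to rt; aqueous potassium sodium tartrate
Reagents that add atoms: N,O-dimethylhydroxylamine hydrochloride, CNOC.Cl
Why: Weinreb aminolysis of a lactone with the aluminium amide made from AlMe3 and the amine salt opens the ring without touching a stereocentre and frees the C6 hydroxyl for a bulky silyl group.

Step 5
Reactants: 6 Weinreb amide diol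
Product: 7 bis(tert-butyldimethylsilyl) ether of 6 (C6–OTBS and C13–OTBS)
Conditions: TBSOTf, 2,6-lutidine, CH2Cl2, −78 to 0 °C
Reagents that add atoms: tert-butyldimethylsilyl trifluoromethanesulfonate, CC(C)(C)[Si](C)(C)OS(=O)(=O)C(F)(F)F
Why: Silylation with a silyl triflate caps both hydroxyls at once, which blocks relactonisation and places a shielding silyl ether next to the future C5 aldehyde.

Step 6
Reactants: 7 bis-silyl ether
Product: 9 (2R,3S,4R)-4-(tert-butyldimethylsilyloxy)-2-[(tert-butyldimethylsilyloxy)methyl]-N-methoxy-N-methyl-5-oxo-3-(2-oxoethyl)pentanamide, via ozonide 8 (not isolated)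
Conditions: O3, CH2Cl2, −78 °C; then PPh3, −78 °C to rt; used crude
Reagents that add atoms: ozone, [O-][O+]=O
Why: Ozonolysis with reductive work-up cleaves the C5=C9 bond to the 1,5-dialdehyde; the α-silyloxy aldehyde is not purified so that C6 is not epimerised.

Step 7
Reactants: 10 pent-1-yn-3-one
Product: 11 (Z)-tert-butyldimethyl(pent-3-en-1-yn-3-yloxy)silane
Conditions: TBSOTf, Et3N, CH2Cl2, −78 to 0 °C
Reagents that add atoms: tert-butyldimethylsilyl trifluoromethanesulfonate, CC(C)(C)[Si](C)(C)OS(=O)(=O)C(F)(F)F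
Why: Soft enolisation with a silyl triflate and an amine should give the thermodynamically preferred (Z)-silyl enol ether (methyl cis to oxygen), the geometry that makes the later allyl unit E-crotyl-like.

Step 8
Reactants: 11 silyloxy enyne
Product: 13 2,2'-[(2R,3Z)-3-(tert-butyldimethylsilyloxy)pent-3-ene-1,2-diyl]bis(4,4,5,5-tetramethyl-1,3,2-dioxaborolane), via dienylboronate 12 (not isolated)
Conditions: CuCl (5 mol %), chiral sulfonate-bearing imidazolinium salt (NHC precursor, 5 mol %), NaOt-Bu (20 mol %), B2(pin)2 (2.1 equiv), MeOH (2.2 equiv), THF, −15 °C to rt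
Reagents that add atoms: bis(pinacolato)diboron, CC1(C)OB(OC1(C)C)B1OC(C)(C)C(C)(C)O1
Why: Copper-catalysed double protoboration of a terminal alkyne with a chiral NHC ligand: syn Cu–B addition and protonation give the (E)-alkenylboronate 12, and a second, enantioselective Cu–B addition places boron on C2, the ligand enantiomer being chosen for the R centre.

Step 9
Reactants: 9 dialdehyde; 13 bis(boronate)
Product: 15 9-epi cycloheptane diol (Weinreb amide; 6α-OTBS, 5β-OH, 1α-OTBS with 1β-vinyl, 10α-CH3, 9α-OH; C7 side chain unchanged), via allylboronate 14 (not isolated)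
Conditions: 13 (1.2 equiv), toluene, 4 Å molecular sieves, rt, then 60 °C; NaHCO3 (aq) work-up
Reagents that add atoms: none
Why: Proposed new method: tandem double allylboration of a 1,5-dialdehyde, a [5+2] annulation. The secondary, E-crotyl-type allylboronate of 13 should add first through a chair transition state to the unbranched C9 aldehyde (the C5 aldehyde is α-branched and shielded by its silyl ether); allylic 1,2-strain with the 2-silyloxy group holds the CH2B(pin) substituent axial, so the boron-bearing stereocentre of 13 sets C9 and C10 (anti adduct, C9 still epimeric to the target) and the transposed primary allylboronate 14 forms with its chain cis to CH2B(pin). 14 then closes the carbocycle by a 7-exo-trig intramolecular allylboration of the C5 aldehyde, creating the C1 quaternary carbinol and C5. In this chair the ring chain is axial on C1 and equatorial on C5 (the cis-2-vinylcycloalkanol outcome of Z-allylboronates) and allylic 1,3-strain keeps H10 in the alkene plane, which should put C5–OH trans and the C10 methyl cis to the C1 silyloxy group. The closest known reactions are the tandem double allylation of 1,4-dicarbonyl compounds with diene-derived 1,2-bis(boronates) to cyclohexane-1,4-diols and the intramolecular allylboration of ω-oxo allylboronates. The step needs aldehyde chemoselectivity in the first addition and reagent control over the remote C6/C7 centres; the bulk of the α-substituted reagent and the shielded, α-branched C5 aldehyde are meant to secure both.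

Step 10
Reactants: 15 9-epi diol
Product: 16 9β-formate of the cycloheptane (C9 inverted; 5β-OH free)
Conditions: HCO2H, PPh3, DIAD, THF, 0 °C to rt
Reagents that add atoms: formic acid, O=CO
Why: Mitsunobu reaction: the unhindered C9 hydroxyl should be activated selectively (the C5 hydroxyl lies between a quaternary carbon and a silyloxy carbon) and displaced with inversion, turning 9α into the required 9β oxygen and masking it as a labile formate.

Step 11
Reactants: 16 formate alcohol; 17 (S)-2-methylbutanoic acid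
Product: 18 5β-[(S)-2-methylbutanoyl] ester of 16
Conditions: DIC, DMAP, CH2Cl2, 0 °C to rt
Reagents that add atoms: none
Why: Steglich esterification (carbodiimide/DMAP) of the only free hydroxyl; the acid is activated without a ketene-forming base, so the S centre of the acyl group is kept.

Step 12
Reactants: 18 vinyl ester
Product: 20 C2 aldehyde (C1 carries OTBS and CHO), via ozonide 19 (not isolated)
Conditions: O3, CH2Cl2, −78 °C; then PPh3, −78 °C to rt
Reagents that add atoms: ozone, [O-][O+]=O
Why: Ozonolysis of the only C=C bond turns the C1 vinyl group into the C2 aldehyde with loss of the terminal carbon as formaldehyde.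

Step 13
Reactants: 20 aldehyde; 21 2-allyl-4,4,5,5-tetramethyl-1,3,2-dioxaborolane
Product: 22 C2 homoallylic alcohol (both C2 epimers)
Conditions: toluene, 50 °C; NaHCO3 (aq) work-up
Reagents that add atoms: none
Why: Allylboration of an aldehyde is neutral and chemoselective (Weinreb amide, esters and formate untouched); the new C2 carbinol centre is oxidised away in step 14.

Step 14
Reactants: 22 homoallylic alcohol
Product: 24 (E)-but-2-enoyl ketone (C2 ketone, C3=C4 trans), via deconjugated enone 23 (not isolated)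
Conditions: Dess–Martin periodinane, NaHCO3, CH2Cl2, rt; then DBU (0.2 equiv), rt
Reagents that add atoms: none
Why: Dess–Martin oxidation gives the β,γ-unsaturated ketone, which base should isomerise into conjugation to the thermodynamically favoured (E)-enone.

Step 15
Reactants: 24 silylated enone
Product: 26 triol lactone (11R-hydroxymethyl lactone; 9β-OH, 1α-OH, 5β-ester), via formate lactone 25 (not isolated)
Conditions: HF·pyridine, THF/pyridine, 0 °C to rt; then NaHCO3, MeOH, rt
Reagents that add atoms: none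
Why: Fluoride-mediated desilylation frees the C6 hydroxyl, which lactonises onto the Weinreb amide under the acidic conditions (cis fusion dictated by C6/C7), and mild methanolysis removes the labile formate without touching the hindered C5 ester.

Step 16
Reactants: 26 triol lactone
Product: 28 target CNP0331957.1, via mesylate 27 (not isolated)
Conditions: MsCl, Et3N, CH2Cl2, −40 °C; then DBU, 0 °C to rt
Reagents that add atoms: none
Why: Selective mesylation of the primary hydroxyl followed by E1cB elimination across C11–C13 installs the exocyclic methylene and erases the C11 centre; C1 is quaternary, so the β-acyloxy ketone cannot eliminate.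

**Compound list**

1 | (S)-2-(cyclopent-2-en-1-yl)acetic acid | OC(=O)C[C@H]1C=CCC1 | starting material
2 | (3aS,6R,6aR)-6-iodohexahydro-2H-cyclopenta[b]furan-2-one | C1C(=O)O[C@@H]2[C@H]1CC[C@H]2I | intermediate
3 | (3aS,6aR)-3,3a,4,6a-tetrahydro-2H-cyclopenta[b]furan-2-one | C1C(=O)O[C@@H]2[C@H]1CC=C2 | intermediate
4 | lithium enolate of 3 | C1=C(O[Li])O[C@@H]2[C@H]1CC=C2 | intermediate (not isolated)
5 | (3R,3aS,6aS)-3-(hydroxymethyl)-3,3a,4,6a-tetrahydro-2H-cyclopenta[b]furan-2-one | OC[C@@H]1C(=O)O[C@@H]2[C@H]1CC=C2 | intermediate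
6 | (2R)-3-hydroxy-2-[(1S,2S)-2-hydroxycyclopent-3-en-1-yl]-N-methoxy-N-methylpropanamide | CON(C)C(=O)[C@@H](CO)[C@@H]1CC=C[C@@H]1O | intermediate
7 | bis(tert-butyldimethylsilyl) ether of 6 | CON(C)C(=O)[C@@H](CO[Si](C)(C)C(C)(C)C)[C@@H]1CC=C[C@@H]1O[Si](C)(C)C(C)(C)C | intermediate
8 | ozonide of 7 (1,2,4-trioxolane across C5/C9, ring-fusion epimers) | CON(C)C(=O)[C@@H](CO[Si](C)(C)C(C)(C)C)[C@@H]1CC2OOC(O2)[C@@H]1O[Si](C)(C)C(C)(C)C | intermediate (not isolated)
9 | (2R,3S,4R)-4-(tert-butyldimethylsilyloxy)-2-[(tert-butyldimethylsilyloxy)methyl]-N-methoxy-N-methyl-5-oxo-3-(2-oxoethyl)pentanamide | CON(C)C(=O)[C@@H](CO[Si](C)(C)C(C)(C)C)[C@H](CC=O)[C@@H](O[Si](C)(C)C(C)(C)C)C=O | intermediate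
10 | pent-1-yn-3-one | CCC(=O)C#C | starting material
11 | (Z)-tert-butyldimethyl(pent-3-en-1-yn-3-yloxy)silane | C/C=C(/C#C)O[Si](C)(C)C(C)(C)C | intermediate
12 | 2-[(1E,3Z)-3-(tert-butyldimethylsilyloxy)penta-1,3-dien-1-yl]-4,4,5,5-tetramethyl-1,3,2-dioxaborolane | C/C=C(O[Si](C)(C)C(C)(C)C)/C=C/B1OC(C)(C)C(C)(C)O1 | intermediate (not isolated)
13 | 2,2'-[(2R,3Z)-3-(tert-butyldimethylsilyloxy)pent-3-ene-1,2-diyl]bis(4,4,5,5-tetramethyl-1,3,2-dioxaborolane) | C/C=C(/[C@@H](CB1OC(C)(C)C(C)(C)O1)B1OC(C)(C)C(C)(C)O1)O[Si](C)(C)C(C)(C)C | intermediate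
14 | mono-allylation product: C9 borate, (9S,10S), primary allylboronate with its chain cis to CH2B(pin), C5 aldehyde free | O=C[C@H](O[Si](C)(C)C(C)(C)C)[C@@H](C[C@H](OB1OC(C)(C)C(C)(C)O1)[C@H](C)/C(O[Si](C)(C)C(C)(C)C)=C\CB1OC(C)(C)C(C)(C)O1)[C@H](CO[Si](C)(C)C(C)(C)C)C(=O)N(C)OC | intermediate (not isolated)
15 | 9-epi cycloheptane diol (6α-OTBS, 5β-OH, 1α-OTBS/1β-vinyl, 10α-CH3, 9α-OH; Weinreb amide side chain on C7) | CON(C)C(=O)[C@@H](CO[Si](C)(C)C(C)(C)C)[C@@H]1C[C@H](O)[C@H](C)[C@@](O[Si](C)(C)C(C)(C)C)(C=C)[C@@H](O)[C@@H]1O[Si](C)(C)C(C)(C)C | intermediate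
16 | 9β-formate (C9 inverted), 5β-OH free | CON(C)C(=O)[C@@H](CO[Si](C)(C)C(C)(C)C)[C@@H]1C[C@@H](OC=O)[C@H](C)[C@@](O[Si](C)(C)C(C)(C)C)(C=C)[C@@H](O)[C@@H]1O[Si](C)(C)C(C)(C)C | intermediate
17 | (S)-2-methylbutanoic acid | CC[C@H](C)C(=O)O | starting material
18 | 5β-[(S)-2-methylbutanoate] of 16 | CON(C)C(=O)[C@@H](CO[Si](C)(C)C(C)(C)C)[C@@H]1C[C@@H](OC=O)[C@H](C)[C@@](O[Si](C)(C)C(C)(C)C)(C=C)[C@@H](OC(=O)[C@@H](C)CC)[C@@H]1O[Si](C)(C)C(C)(C)C | intermediate
19 | ozonide of 18 (1,2,4-trioxolane on C1, epimers) | CON(C)C(=O)[C@@H](CO[Si](C)(C)C(C)(C)C)[C@@H]1C[C@@H](OC=O)[C@H](C)[C@@](O[Si](C)(C)C(C)(C)C)(C2OCOO2)[C@@H](OC(=O)[C@@H](C)CC)[C@@H]1O[Si](C)(C)C(C)(C)C | intermediate (not isolated)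
20 | C2 aldehyde (C1: OTBS and CHO) | CON(C)C(=O)[C@@H](CO[Si](C)(C)C(C)(C)C)[C@@H]1C[C@@H](OC=O)[C@H](C)[C@@](O[Si](C)(C)C(C)(C)C)(C=O)[C@@H](OC(=O)[C@@H](C)CC)[C@@H]1O[Si](C)(C)C(C)(C)C | intermediate
21 | 2-allyl-4,4,5,5-tetramethyl-1,3,2-dioxaborolane | C=CCB1OC(C)(C)C(C)(C)O1 | starting material
22 | C2 homoallylic alcohol (C2 epimers) | CON(C)C(=O)[C@@H](CO[Si](C)(C)C(C)(C)C)[C@@H]1C[C@@H](OC=O)[C@H](C)[C@@](O[Si](C)(C)C(C)(C)C)(C(O)CC=C)[C@@H](OC(=O)[C@@H](C)CC)[C@@H]1O[Si](C)(C)C(C)(C)C | intermediate
23 | β,γ-unsaturated ketone (but-3-enoyl on C1) | CON(C)C(=O)[C@@H](CO[Si](C)(C)C(C)(C)C)[C@@H]1C[C@@H](OC=O)[C@H](C)[C@@](O[Si](C)(C)C(C)(C)C)(C(=O)CC=C)[C@@H](OC(=O)[C@@H](C)CC)[C@@H]1O[Si](C)(C)C(C)(C)C | intermediate (not isolated)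
24 | (E)-but-2-enoyl ketone, fully protected | CON(C)C(=O)[C@@H](CO[Si](C)(C)C(C)(C)C)[C@@H]1C[C@@H](OC=O)[C@H](C)[C@@](O[Si](C)(C)C(C)(C)C)(C(=O)/C=C/C)[C@@H](OC(=O)[C@@H](C)CC)[C@@H]1O[Si](C)(C)C(C)(C)C | intermediate
25 | cis-fused γ-lactone with 9β-formate, 13-OH and 1α-OH | OC[C@@H]1C(=O)O[C@@H]2[C@H]1C[C@@H](OC=O)[C@H](C)[C@@](O)(C(=O)/C=C/C)[C@H]2OC(=O)[C@@H](C)CC | intermediate (not isolated)
26 | triol lactone (11R-hydroxymethyl; 9β-OH, 1α-OH) | OC[C@@H]1C(=O)O[C@@H]2[C@H]1C[C@@H](O)[C@H](C)[C@@](O)(C(=O)/C=C/C)[C@H]2OC(=O)[C@@H](C)CC | intermediate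
27 | C13 mesylate of 26 | CS(=O)(=O)OC[C@@H]1C(=O)O[C@@H]2[C@H]1C[C@@H](O)[C@H](C)[C@@](O)(C(=O)/C=C/C)[C@H]2OC(=O)[C@@H](C)CC | intermediate (not isolated)
28 | CNP0331957.1 | C=C1C(=O)O[C@@H]2[C@H]1C[C@@H](O)[C@H](C)[C@@](O)(C(=O)/C=C/C)[C@H]2OC(=O)[C@@H](C)CC | target

**Step count and risks**

Total steps: 16. Longest linear sequence: 14 steps (steps 1–6 and 9–16 from 1); steps 7–8 make the boron reagent in a two-step side branch.

Steps most likely to fail:

1. Step 9 (proposed new method). The first allylation may lose chemoselectivity between the two aldehydes, giving the regio-reversed annulation, or the seven-membered closure may stall at the mono-adduct. The fallback sets out from 7 and returns at 15, using known reactions only. Ozonolysis of 7 in CH2Cl2/MeOH with NaHCO3, then TsOH, then NaHCO3/Me2S (terminus-differentiating ozonolysis) should give the aldehyde acetal F1; only C9 is a free aldehyde, because the carbonyl oxide forms at the alkene carbon remote from the allylic silyloxy group. Reagent 13 then adds once, by ordinary intermolecular allylboration, to give the allylboronate acetal F2. Hydrolysis of the acetal with LiBF4 in wet MeCN liberates the C5 aldehyde, which should cyclise by intramolecular allylboration to 15.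

2. Step 8. The second copper–boron addition may go astray on the boryl diene, the silyl enol ether may be methanolysed, or enantiocontrol may be poor. The fallback sets out from 11 and returns at 15. Semihydrogenation of the alkyne (H2, Pd/CaCO3 poisoned with Pb(OAc)2, quinoline) gives the diene F3. Phosphine-free Pt(dba)2-catalysed diboration with B2(pin)2, which is expected to add 1,2 across the terminal double bond, gives the racemic bis(boronate) F4. F4 is used in twofold amount in step 9; only its R enantiomer leads to 15, and the diastereomer from the S enantiomer is removed by chromatography.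

3. Step 10. The C5 hydroxyl may attack the activated C9 (transannular ether formation), or elimination may compete with inversion. The fallback sets out from 15 and returns at 18. Selective silylation of the C9 hydroxyl (TESCl, imidazole) gives F5; esterification of the C5 hydroxyl as in step 11 gives F6; PPTS in MeOH removes only the triethylsilyl group to give the alcohol F7; Mitsunobu inversion of F7 with formic acid, now without a free neighbouring hydroxyl, gives 18.

**Further compounds**

F1 | step 9 | aldehyde acetal: C9 aldehyde, C5 dimethyl acetal, otherwise as 9 | CON(C)C(=O)[C@@H](CO[Si](C)(C)C(C)(C)C)[C@H](CC=O)[C@@H](O[Si](C)(C)C(C)(C)C)C(OC)OC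
F2 | step 9 | mono-allylation product of F1 (as 14, with C5 as dimethyl acetal) | COC(OC)[C@H](O[Si](C)(C)C(C)(C)C)[C@@H](C[C@H](OB1OC(C)(C)C(C)(C)O1)[C@H](C)/C(O[Si](C)(C)C(C)(C)C)=C\CB1OC(C)(C)C(C)(C)O1)[C@H](CO[Si](C)(C)C(C)(C)C)C(=O)N(C)OC
F3 | step 8 | (Z)-tert-butyldimethyl(penta-1,3-dien-3-yloxy)silane | C/C=C(/C=C)O[Si](C)(C)C(C)(C)C
F4 | step 8 | racemic 13 | C/C=C(/C(CB1OC(C)(C)C(C)(C)O1)B1OC(C)(C)C(C)(C)O1)O[Si](C)(C)C(C)(C)C
F5 | step 10 | 9α-triethylsilyl ether of 15 | CON(C)C(=O)[C@@H](CO[Si](C)(C)C(C)(C)C)[C@@H]1C[C@H](O[Si](CC)(CC)CC)[C@H](C)[C@@](O[Si](C)(C)C(C)(C)C)(C=C)[C@@H](O)[C@@H]1O[Si](C)(C)C(C)(C)C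
F6 | step 10 | 5β-[(S)-2-methylbutanoate] of F5 | CON(C)C(=O)[C@@H](CO[Si](C)(C)C(C)(C)C)[C@@H]1C[C@H](O[Si](CC)(CC)CC)[C@H](C)[C@@](O[Si](C)(C)C(C)(C)C)(C=C)[C@@H](OC(=O)[C@@H](C)CC)[C@@H]1O[Si](C)(C)C(C)(C)C
F7 | step 10 | 9α-alcohol 5β-ester (F6 without the triethylsilyl group) | CON(C)C(=O)[C@@H](CO[Si](C)(C)C(C)(C)C)[C@@H]1C[C@H](O)[C@H](C)[C@@](O[Si](C)(C)C(C)(C)C)(C=C)[C@@H](OC(=O)[C@@H](C)CC)[C@@H]1O[Si](C)(C)C(C)(C)C
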